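The flask carries 1.50 moles of coupling partner per mole of the two substrates together, so the partner can cover both. I ask how much contact a substrate molecule gets by the asked time.

| setting | delta | gamma | theta | flask |
|---|---|---|---|---|
| left-handed substrate | 0.25 M | 0.25 M | 0.25 M | 0.25 M |
| right-handed substrate | 0.25 M | 0.25 M | 0.25 M | 0.25 M |
| coupling partner | 0.75 M (fed, over 25 h) | 0.75 M (fed, over 25 h) | 1.5 M (fed, over 25 h) | 0.750 M (fed, over 25 h) |
| catalyst | 8 mM | 12 mM | 16 mM | 16 mM |
| remark | run made earlier; the fed solution adds 0.10 times the starting volume | run made earlier; the fed solution adds 0.10 times the starting volume | run made earlier; the fed solution adds 0.10 times the starting volume | the fed solution adds 0.10 times the starting volume |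
| time |  |  |  | 2.0 d |

| run | time / h | left-handed substrate / % | right-handed substrate / % | left-handed product / % |
|---|---|---|---|---|
| delta | 6.00 | 46 | 51 | 5 |
| delta | 12.0 | 45 | 45 | 9 |
| delta | 15.0 | 40 | 48 | 9 |
| delta | 20.0 | 37 | 47 | 20 |
| delta | 30.0 | 24 | 42 | 28 |
| delta | 40.0 | 25 | 35 | 36 |
| gamma | 3.00 | 49 | 50 | 2 |
| gamma | 5.00 | 44 | 49 | 2 |
| gamma | 8.00 | 43 | 49 | 6 |
| gamma | 10.0 | 46 | 49 | 11 |
| gamma | 15.0 | 36 | 49 | 14 |
| gamma | 25.0 | 24 | 39 | 31 |
| gamma | 40.0 | 16 | 32 | 43 |
| theta | 3.00 | 49 | 52 | 7 |
| theta | 6.00 | 46 | 49 | 8 |
| theta | 10.0 | 34 | 47 | 18 |
| theta | 20.0 | 12 | 37 | 39 |
| theta | 40.0 | 4 | 16 | 60 |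

(scatter of a reading: 2 percentage points)

1. part of the left-handed substrate and right-handed substrate charged together that has reacted at 2.0 d
2. excess of left-handed product over right-handed product in the product at 2.0 d
3. excess of right-handed substrate over left-handed substrate among what is left of the two at 2.0 d

- catalyst is single-handed; left-handed substrate and right-handed substrate are mirror images of each other, charged as a racemate, each of them at the stated concentration
- charges are per starting volume, the dose included; the dosed solution carries all of it
- steps under discussion: coupling partner + catalyst + left-handed substrate -> catalyst + left-handed product; left-handed substrate <-> right-handed substrate; coupling partner + catalyst + right-handed substrate -> catalyst + right-handed product; left-handed product <-> right-handed product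
- an excess is the difference of the two amounts in percent of their sum
- an excess is below zero if the other one leads

I follow one substrate molecule. By the listed steps it couples on meeting catalyst and partner together, so its chance per hour scales with their product, which makes it pseudo-first-order in substrate. The contact number of the flask is 2.58: catalyst times charged partner times the clock less half the dosing time, scaled to delta at 40.0 h. I count the dose that way because partner arrives steadily and its feed ends before either clock. Depth is the natural logarithm of charged over left, for both substrates together. By this reckoning, equal contact should give equal depth.

I turn the catalyst first. By hand, gamma's contact is 1.50 times delta's, and depth should follow. The readings take depth from 0.511 to 0.734, a factor of 1.44.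

Next I turn the partner. Theta has more of it than delta and more catalyst too, so two settings differ, for a contact of 4.00. By hand that means depth 2.04, but the reading is 1.61, less than proportion. In theta at 40.0 h, right-handed substrate reads 16%, more than the left-handed 4%.

Dosing time I cannot turn on these runs: delta, gamma and theta share 25 h.

The contact number of the flask lies above gamma's and below theta's, so I interpolate depth to 1.11, which means 67.1% reacted. Contact counts reaction, not handedness, so I draw no excess from it.

The forecast gives 65% reacted, less than mine, with excesses of 63% in the product and 45% in the substrate, and it says “Product racemisation cannot be identified from these data”.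

The flask gives 67.0% reacted, 48.0% excess of left-handed product and 38.4% excess of right-handed substrate.

    coupling partner + catalyst + left-handed substrate → catalyst + left-handed product (k = 0.00310 /M²/s)
    left-handed substrate ⇌ right-handed substrate (k = 9.10 × 10⁻⁶ /s)
    coupling partner + catalyst + right-handed substrate → catalyst + right-handed product (k = 2.30 × 10⁻⁴ /M²/s)
    left-handed product ⇌ right-handed product (k = 2.70 × 10⁻⁶ /s)

On this flask the contact number gave 67.1%, beside the 67.0% reacted. The neighbouring flask keeps the recipe but charges 0.30 M of coupling partner. Its contact number is 1.03, close to delta's, so the same reckoning gives depth 0.528 and 41.0% reacted. It stands at 37.2%, less than that. Its partner is down to 38% of its charge at 2.0 d, less than the flask's 55%.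

Readings and results stem from a simulated flask from invented constants, and the scatter is random.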